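The readings were generated by integration with made-up constants.

We read each run at one moment, the end of the dose, and freeze one thing there: the rate constant at which free monomer goes into chains.

| setting | midnight | autumn | spring | flask |
|---|---|---|---|---|
| free monomer | 34 mM (fed, over 2.5 h) | 53 mM (fed, over 2.5 h) | 24 mM (fed, over 2.5 h) | 24 mM (fed, over 2.5 h) |
| initiator | 0.2 mol% | 0.2 mol% | 0.3 mol% | 0.2 mol% |
| remark | run made earlier | run made earlier | run made earlier |  |
| time |  |  |  | 2.5 h |

| run | time / h | monomer in chains / % | free monomer / % |
|---|---|---|---|
| midnight | 0.417 | 0.4 | 13.5 |
| midnight | 0.833 | 2.9 | 30.2 |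
| midnight | 1.33 | 6.5 | 46.8 |
| midnight | 1.50 | 9.4 | 52.1 |
| midnight | 2.00 | 17.7 | 63.0 |
| midnight | 2.50 | 25.7 | 73.7 |
| autumn | 0.417 | 0 | 15.4 |
| autumn | 0.833 | 2.9 | 29.9 |
| autumn | 1.33 | 12.1 | 40.8 |
| autumn | 1.50 | 15.5 | 43.3 |
| autumn | 2.00 | 30.1 | 54.1 |
| autumn | 2.50 | 40.4 | 58.9 |
| spring | 0.500 | 0.1 | 20.3 |
| spring | 1.00 | 4.4 | 37.3 |
| spring | 1.50 | 8.4 | 51.8 |
| spring | 2.00 | 15.4 | 62.4 |
| spring | 2.50 | 26.9 | 74.1 |

(readings scatter by 1 percentage point)

- the average divides the monomer in chains by the number of chains begun, living and dead together
- the earlier runs do not show the number of chains; that part of a forecast is a guess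
- percentages count the whole charge, also what has not yet gone in

* average number of monomer units in a chain (chains begun, living or dead) at 2.5 h
* part of the free monomer that has reacted at 2.5 h

1. With that constant frozen, loss of free monomer is pseudo-first-order. A portion fed evenly stays on average 1.25 h, so m, the fraction of the charge still free at the end, is roughly the exponential of minus the constant times that stay.

2. We take the constant to follow the initiator charged per starting volume. The spring run, with the same free monomer charge as this flask, was charged with 0.0720 mM of initiator and ends at m = 74.1%, which gives 4.16 /mM. We call this the loss number: ln(1/m) divided by the initiator charged per starting volume. It is a reading and carries the scatter.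

3. The midnight run reads 4.49 /mM and the autumn run, at the same loading with more free monomer, reads higher, 4.99 /mM. We therefore carry the spring value, read at this flask's free monomer charge, to the flask.

4. The flask is charged with 0.0480 mM of initiator, so our c is 18.1%. If every initiator began one chain, dp would be c divided by the loading, 90.6. The runs do not show the number of chains, so this figure is a guess.

The forecast gives c = 18% (15% to 21%) and dp = 105 (80 to 200), and says of dp: “Incomplete initiation would raise it, but the runs cannot show this”. Its dp is higher than our figure.

The flask gives c = 18.8% and dp = 193.

    free monomer + initiator → living end + monomer in chains (k = 0.0510 /M/s)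
    free monomer + living end → monomer in chains + living end, rate k2*[living end]*[free monomer] (k = 2.30 /M/s)
    initiator → spent initiator A (k = 2.20 × 10⁻⁴ /s)
    initiator + monomer in chains → spent initiator B (k = 0.0780 /M/s)

The flask's loss number is thus 4.34 /mM, and it ends with 0.0233 mM of living end and 0.0235 mM of spent initiator A. A neighbouring flask, charged with 96 mM of free monomer at the same loading, is charged with 0.192 mM of initiator. The autumn loss number, from the largest charge among the runs, gives it c = 61.7%. That neighbour gave 62.4%, a loss number of 5.09 /mM, and dp = 504.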